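**Conventions.** Isoflavone numbering is used for the core (rings A, B, C; O1, C2 to C8a, C1' to C6'). The C6 chain is C1'' (benzylic CH2), C2'' (carbinol carbon), C3'' (alkene carbon bearing the methyl group) and C4'' (terminal CH2). The C8 prenyl group starts at C1'''. TBS = tert-butyldimethylsilyl. Remark on the chemistry: the target structure is read as (R) at C2'', and the route is built for that enantiomer.

## The problem

The skeleton of target 18 is genistein (1) with two different C5 chains on the only two free carbons of ring A: a prenyl group on C8 and a 2-hydroxy-3-methylbut-3-enyl group on C6. Rings A, B and C need not be built, but C6 and C8 are activated by the same three oxygens and must be alkylated one after the other with full positional control, ending in a hexasubstituted ring A. There is one stereocenter, C2'' (R), a secondary allylic carbinol. No other stereo element exists in the molecule, so C2'' must be set by a chiral reagent or catalyst.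

Several groups limit the chemistry. The prenyl alkene cyclizes onto neighbouring phenols under acid and is attacked by undirected electrophilic oxidants. The C2'' oxygen is allylic and is flanked by O5 and O7, so acid or an activated C2''/C3'' invites dihydrofuran or dihydropyran closure. The pyranone ring C is opened by hydroxide and attacked by hard hydride or hydrogenation. Protecting groups must therefore come off without acid, hydrogen or strong base.

The feature that opens the problem is that CH(OH)-C(CH3)=CH2 at C2''-C3''-C4'' is the 1,3-transposed form of a primary (E)-allylic alcohol, C2''H=C3''(CH3)-C4''H2OH. That primary hydroxyl can bind a chiral titanium catalyst, which controls the face at C2'' and gives the C6 chain a handle that the C8 prenyl group lacks.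

## Retrosynthesis

**18 from 17.** No skeletal bond is cut; three aryl O-Si bonds are. Silyl ethers on O5, O7 and O4' are preferred to benzyl, methyl or acetal groups because fluoride removes them without acid, hydrogen or Lewis acid. The precursor 17 is the tris-TBS ether of the target. The forward step only has to spare the prenyl group, the allylic alcohol and ring C.

**17 from 16 and 15.** The C3''=C4'' alkene is traced back to a C4''-I bond and a C3''-O bond, that is, to the epoxy iodide 16 and from there to the epoxy alcohol 15. The neighbouring cuts are worse. Cutting C2''-C3'' would add an isopropenyl metal to an enolizable arylacetaldehyde in the presence of the pyranone. Cutting C1''-C2'' would need a carbanion at C6 of a hexasubstituted ring. The transposition keeps all chemistry on the chain and never breaks the C2''-O bond, so 15 already contains the stereocenter. The forward steps are a substitution at C4'' and a two-electron reduction that must not open the epoxide in any other way.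

**15 from 14.** The two C-O bonds of the oxirane (C2''-O and C3''-O) are cut, leading to the (E)-allylic alcohol 14, which has no stereocenter. This is the step that carries the plan. The primary hydroxyl makes the C6 alkene the only one a titanium tartrate catalyst will epoxidize, and the tartrate enantiomer chooses the face. An undirected chiral oxidant would not tell the C6 chain from the prenyl group. The forward reaction must give the (2R,3R) epoxide and leave the prenyl and C2=C3 bonds alone.

**14 from 13, and 13 from 11 and 12.** Alcohol 14 comes from enal 13 by 1,2-reduction. The C2''=C3'' bond of 13 is cut by cross-metathesis into the 6-allyl compound 11 and methacrolein (12). Allylic oxidation of a 6-prenyl group would be shorter, but it could not distinguish the C6 chain from the C8 prenyl group. An allyl group is different in kind from a prenyl group: monosubstituted against trisubstituted. The forward metathesis must be E-selective and must discriminate between these two alkenes; the reduction must spare the pyranone.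

**11 from 10, 8, 6 and 7.** The C6-C1'' bond is cut through an ortho-Claisen rearrangement of the 5-O-allyl ether 8, made from phenol 6 and allyl alcohol (7). Phenol 10, the Claisen product, is then silylated at O5 to give 11. With C8 already occupied and C4a without hydrogen, the allyl group can only end on C6. The ether is made under Mitsunobu conditions and not with allyl halide and carbonate, because carbonate strips the 7-O-silyl group and the freed 7-hydroxyl would be alkylated. Capping O5 is needed later: a free phenol next to the C6 chain would bind titanium and open the epoxide.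

**6 from 4, 2 and 3.** The C8-C1''' bond is cut through a para-Claisen-Cope rearrangement of the 5-O-prenyl ether 4, made from phenol 2 and prenol (3). The prenyl group is put in first, while C6 still carries hydrogen. The oxygen-bound prenyl group passes through C6 and arrives on C8 with its normal connectivity after two [3,3] shifts. This is catalysed by Eu(fod)3, the trivalent europium tris(6,6,7,7,8,8,8-heptafluoro-2,2-dimethyl-3,5-octanedionate). Direct C-prenylation of a phloroglucinol-type ring gives mixtures of C6, C8 and O-alkylated products and was not considered further.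

**2 from 1.** Genistein (1) is silylated at O7 and O4'. The hydrogen-bonded 5-hydroxyl stays free and becomes the anchor for both sigmatropic alkylations.

## Roads not taken

**Alternative 1:** ring C is cut at C4-C4a and O1-C2. In the forward direction, halogen-lithium exchange on the aryl bromide A1 gives an aryllithium at C4a. It takes the 3-methoxy-2-arylacryloyl group from the neighbouring oxygen (anionic Fries shift), and the freed phenoxide displaces methoxide at C2 to close ring C, giving the protected isoflavone A2.
- Merits: the substitution pattern of ring A is fixed in a benzene precursor, so there is no C6/C8 question at all. In this respect it is better than the chosen plan. The ring closure is a low-temperature cascade.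
- Weak points: it does nothing for the stereocenter. A1 must already contain C2'' as a protected carbinol, made by a separate asymmetric sequence on a hexasubstituted benzene. A1 itself needs many steps. The exchange must outrun attack of the alkyllithium on the aryl ester. The alkoxymethyl ethers of A2 come off only with acid or forcing fluoride, which the prenyl and allylic alcohol groups tolerate poorly.
- Comparison: the chosen plan gives up the built-in positional certainty. Against it stand a commercial starting material that already has rings A to C and all oxygens, two sigmatropic steps whose regiochemistry follows from which positions are free, and a catalytic step that sets C2''.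

**Alternative 2:** the chain is cut at C6-C1'' and C2''-C3''. In the forward direction, the borate made from vinylboronic ester A4 and isopropenyllithium A5 is coupled with the C6 aryl iodide A3 under Pd(OAc)2 (divalent palladium) and a chiral MandyPhos-type ligand. The aryl group adds to the vinyl terminus while the isopropenyl group migrates from boron to carbon, giving the secondary allylic boronate A6; oxidation of the C-B bond with retention and ester cleavage would then lead to 18.
- Merits: two C-C bonds and the stereocenter are made in one step, and the route is more convergent. On paper it is shorter than the chosen plan.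
- Weak points: the electrophile is an electron-rich aryl iodide with two ortho substituents, the hardest case for oxidative addition and for the alkene-binding step. Iodide is a poorer partner than triflate in this chemistry. The product is an allylic boronate that can undergo 1,3-borotropic shift to the achiral primary isomer. The aryl acetates and the pyranone are exposed to organolithium-derived species and later to basic peroxide. A3 requires iodination at C6 in the presence of the prenyl alkene.
- Comparison: the chosen plan is longer. It sets against this a stereo-defining step on a remote, unhindered primary allylic alcohol of a well-understood substrate class, three atoms from the crowded ring, and no organometallic reagent in the presence of ring C.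

**Alternative 3:** ring A is cut at C8-C8a, C5-C6, C7-C8 and C4a-C5. In the forward direction, irradiation of the pyranonyl diazo ketone A7 with the chiral siloxyalkyne A8 triggers a Wolff shift, a ketene-alkyne (2+2) addition, four-electron ring opening and six-electron closure onto the pyranone, giving the isoflavone A9 with free 5-OH and a differentiated 7-O-silyl group.
- Merits: full regiocontrol of a hexasubstituted ring in one step, differentiated oxygens, and convergence. In regiocontrol it is at least as good as the chosen plan.
- Weak points: A7 and A8 each need a multistep synthesis, and A8 must already contain C2'', so the stereochemical problem is only moved. The carbene from an alkyl-substituted diazo ketone can undergo 1,2-hydrogen shift or cyclopropanate its own prenyl alkene instead of the Wolff shift. The ketene can add to the prenyl or isopropenyl alkenes. The 4-pyranone is itself a photoactive chromophore.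
- Comparison: the chosen plan cannot match the one-step ring construction, but it needs none. Genistein supplies ring A, and step count and risk both favour functionalizing it.

Key step: step 9

## Route

Step 1
Reactants: 1 genistein (5,7,4'-trihydroxyisoflavone)
Product: 2 7,4'-bis-O-TBS-genistein (5-hydroxyl free)
Conditions: TBSCl (2.3 equiv), imidazole, DMF, 0 °C to rt
Reagents that add atoms: tert-butyldimethylsilyl chloride (TBSCl), CC(C)(C)[Si](C)(C)Cl
Why: Selective phenol silylation: the 7- and 4'-hydroxyls react with the silyl chloride, whereas the 5-hydroxyl is held in a hydrogen bond to the C4 carbonyl and is not silylated under these conditions.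

Step 2
Reactants: 2 7,4'-bis-O-TBS-genistein; 3 prenol (3-methylbut-2-en-1-ol)
Product: 4 5-O-prenyl-7,4'-bis-O-TBS-genistein
Conditions: PPh3, DIAD, THF, 0 °C to rt
Reagents that add atoms: none
Why: Mitsunobu etherification: the hydrogen-bonded 5-OH is acidic enough to be alkylated at the primary carbon of the activated prenol, and the base-free conditions spare the aryl silyl ethers that carbonate would cleave.

Step 3
Reactants: 4 5-O-prenyl-7,4'-bis-O-TBS-genistein
Product: 6 5-hydroxy-8-prenyl-7,4'-bis-O-TBS-genistein, via C6 reverse-prenyl ortho-dienone 5 (not isolated)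
Conditions: Eu(fod)3 (10 mol%), CHCl3, 60 °C
Reagents that add atoms: none
Why: para-Claisen-Cope rearrangement: europium chelated between O5 and the C4 carbonyl accelerates the [3,3] shift of the prenyl ether to C6 (dienone 5), a second [3,3] (Cope) shift carries the 1,1-dimethylallyl group on to C8 with the normal prenyl connectivity restored, and enolization gives phenol 6.

Step 4
Reactants: 6 5-hydroxy-8-prenyl-7,4'-bis-O-TBS-genistein; 7 allyl alcohol
Product: 8 5-O-allyl-8-prenyl-7,4'-bis-O-TBS-genistein
Conditions: PPh3, DIAD, THF, 0 °C to rt
Reagents that add atoms: none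
Why: Mitsunobu etherification as in step 2; O5 is the only free hydroxyl and the neutral medium again protects the 7-O-silyl ether.

Step 5
Reactants: 8 5-O-allyl-8-prenyl-7,4'-bis-O-TBS-genistein
Product: 10 6-allyl-5-hydroxy-8-prenyl-7,4'-bis-O-TBS-genistein, via C6 allyl ortho-dienone 9 (not isolated)
Conditions: PhNEt2, 190 °C, sealed tube
Reagents that add atoms: none
Why: Aromatic ortho-Claisen rearrangement: the [3,3] shift can only reach C6 because C4a has no hydrogen and C8 is occupied, dienone 9 enolizes to the hydrogen-bonded phenol, and an unsubstituted allyl group cannot give a chain isomer.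

Step 6
Reactants: 10 6-allyl-5-hydroxy-8-prenyl-7,4'-bis-O-TBS-genistein
Product: 11 6-allyl-8-prenyl-5,7,4'-tris-O-TBS-genistein
Conditions: TBSOTf, 2,6-lutidine, CH2Cl2, 0 °C to rt
Reagents that add atoms: tert-butyldimethylsilyl triflate (TBSOTf), CC(C)(C)[Si](C)(C)OS(=O)(=O)C(F)(F)F
Why: Phenol silylation with a silyl triflate: the hindered, hydrogen-bonded 5-OH resists the chloride (step 1) but should yield to the far more electrophilic triflate; O5 must be capped because a free phenol next to the C6 chain would bind titanium in step 9 and open the epoxide.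

Step 7
Reactants: 11 6-allyl-8-prenyl-5,7,4'-tris-O-TBS-genistein; 12 methacrolein (2-methylpropenal)
Product: 13 6-[(E)-3-methyl-4-oxobut-2-enyl]-8-prenyl-5,7,4'-tris-O-TBS-genistein
Conditions: methacrolein (10 equiv), second-generation Hoveyda-Grubbs catalyst (5 mol%), 1,4-benzoquinone (10 mol%), CH2Cl2, 40 °C
Reagents that add atoms: none
Why: Olefin cross-metathesis: the monosubstituted allyl alkene engages the ruthenium carbene readily and couples with excess methacrolein to the conjugated, thermodynamically favoured (E)-enal, while the trisubstituted prenyl alkene and the pyranone C2=C3 bond react far more slowly; benzoquinone suppresses hydride-induced double-bond migration.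

Step 8
Reactants: 13 6-[(E)-3-methyl-4-oxobut-2-enyl]-8-prenyl-5,7,4'-tris-O-TBS-genistein
Product: 14 6-[(E)-4-hydroxy-3-methylbut-2-enyl]-8-prenyl-5,7,4'-tris-O-TBS-genistein
Conditions: NaBH4, CeCl3·7H2O, MeOH/THF, -40 °C
Reagents that add atoms: none
Why: Luche reduction: cerium-activated borohydride adds 1,2 to the enal much faster than to the vinylogous ester carbonyl of ring C, and low temperature with short contact limits methanolysis of the aryl silyl ethers.

Step 9
Reactants: 14 6-[(E)-4-hydroxy-3-methylbut-2-enyl]-8-prenyl-5,7,4'-tris-O-TBS-genistein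
Product: 15 6-{[(2R,3R)-3-(hydroxymethyl)-3-methyloxiran-2-yl]methyl}-8-prenyl-5,7,4'-tris-O-TBS-genistein
Conditions: Ti(OiPr)4 (20 mol%), D-(-)-diisopropyl tartrate (24 mol%), TBHP (2 equiv, in decane), 4 Å MS, CH2Cl2, -20 °C
Reagents that add atoms: tert-butyl hydroperoxide (TBHP), CC(C)(C)OO
Why: This is a Katsuki-Sharpless asymmetric epoxidation of an (E)-2-methyl-2-alken-1-ol, the closest known substrate class. The allylic alkoxide of 14 and the tert-butyl peroxide exchange onto one tetravalent titanium of the dimeric titanium tartrate complex, and the bound peroxide oxygen is passed to the alkene in a concerted step. The oxirane therefore closes by one-step oxygen-atom transfer, a (2+1) addition that forms both C-O bonds on the same face, so the E geometry of 14 becomes the trans arrangement of C4'' and C1'' on the ring. The absolute configuration of both new stereocenters is set by the tartrate: the D-(-)-ester delivers oxygen to the face that gives the (2R,3R)-epoxy alcohol, the mirror image of the (2S,3S) products this substrate class gives with the L-(+)-ester. Chemoselectivity rests on the hydroxyl group, since only an alkene whose allylic oxygen is bound to titanium is epoxidized at a useful rate; the C8 prenyl alkene has no hydroxyl and the C2=C3 bond is electron-poor. Silyl groups on O5 and O7 remove the phenols that could chelate titanium or attack C2'' of the product, and the molecular sieves keep the catalyst turning over and suppress titanium-assisted opening.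

Step 10
Reactants: 15 6-{[(2R,3R)-3-(hydroxymethyl)-3-methyloxiran-2-yl]methyl}-8-prenyl-5,7,4'-tris-O-TBS-genistein
Product: 16 6-{[(2R,3S)-3-(iodomethyl)-3-methyloxiran-2-yl]methyl}-8-prenyl-5,7,4'-tris-O-TBS-genistein
Conditions: I2, PPh3, imidazole, THF, 0 °C
Reagents that add atoms: iodine (I2), II
Why: Appel-type iodination: the primary hydroxyl is activated as an alkoxyphosphonium ion and displaced by iodide while imidazole buffers the medium; no stereocenter is touched, and the descriptor of the quaternary carbon changes from R to S only because CH2I outranks the ring carbon.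

Step 11
Reactants: 16 6-{[(2R,3S)-3-(iodomethyl)-3-methyloxiran-2-yl]methyl}-8-prenyl-5,7,4'-tris-O-TBS-genistein
Product: 17 6-[(2R)-2-hydroxy-3-methylbut-3-enyl]-8-prenyl-5,7,4'-tris-O-TBS-genistein
Conditions: Zn dust, AcOH, EtOH/THF, 40 °C
Reagents that add atoms: none
Why: Reductive ring opening of a 2,3-epoxy iodide: zinc reduces the C4''-I bond and the carbanion equivalent expels the epoxide oxygen from C3'', creating the C3''=C4'' bond; the C2''-O bond is never broken, so C2'' keeps its configuration (R).

Step 12
Reactants: 17 6-[(2R)-2-hydroxy-3-methylbut-3-enyl]-8-prenyl-5,7,4'-tris-O-TBS-genistein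
Product: 18 6-[(2R)-2-hydroxy-3-methylbut-3-enyl]-8-prenylgenistein (CNP0105386.1)
Conditions: TBAF, AcOH, THF, 0 °C to rt
Reagents that add atoms: none
Why: Fluoride desilylation: the three aryl O-Si bonds are cleaved by fluoride, acetic acid buffers the phenoxides, and the non-acidic, non-reductive medium leaves the prenyl group, the allylic alcohol, ring C and C2'' untouched; a silyl group that had wandered to the C2'' oxygen would be removed by the same reagent.

## Compound list

1 | genistein (5,7,4'-trihydroxyisoflavone) | O=c1c(-c2ccc(O)cc2)coc2cc(O)cc(O)c12 | starting material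
2 | 7,4'-bis-O-TBS-genistein | O=c1c(-c2ccc(O[Si](C)(C)C(C)(C)C)cc2)coc2cc(O[Si](C)(C)C(C)(C)C)cc(O)c12 | intermediate
3 | prenol (3-methylbut-2-en-1-ol) | CC(C)=CCO | starting material
4 | 5-O-prenyl-7,4'-bis-O-TBS-genistein | O=c1c(-c2ccc(O[Si](C)(C)C(C)(C)C)cc2)coc2cc(O[Si](C)(C)C(C)(C)C)cc(OCC=C(C)C)c12 | intermediate
5 | transient ortho-dienone: 6-(2-methylbut-3-en-2-yl)-7-(TBS-oxy)-3-[4-(TBS-oxy)phenyl]-6H-chromene-4,5-dione (C6 sp3, racemic) | O=C1C(-c2ccc(O[Si](C)(C)C(C)(C)C)cc2)=COC2=C1C(=O)C(C(C)(C)C=C)C(O[Si](C)(C)C(C)(C)C)=C2 | intermediate
6 | 5-hydroxy-8-prenyl-7,4'-bis-O-TBS-genistein | O=c1c(-c2ccc(O[Si](C)(C)C(C)(C)C)cc2)coc2c(CC=C(C)C)c(O[Si](C)(C)C(C)(C)C)cc(O)c12 | intermediate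
7 | allyl alcohol (prop-2-en-1-ol) | C=CCO | starting material
8 | 5-O-allyl-8-prenyl-7,4'-bis-O-TBS-genistein | O=c1c(-c2ccc(O[Si](C)(C)C(C)(C)C)cc2)coc2c(CC=C(C)C)c(O[Si](C)(C)C(C)(C)C)cc(OCC=C)c12 | intermediate
9 | transient ortho-dienone: 6-allyl-8-prenyl-7-(TBS-oxy)-3-[4-(TBS-oxy)phenyl]-6H-chromene-4,5-dione (C6 sp3, racemic) | O=C1C(-c2ccc(O[Si](C)(C)C(C)(C)C)cc2)=COC2=C1C(=O)C(CC=C)C(O[Si](C)(C)C(C)(C)C)=C2CC=C(C)C | intermediate
10 | 6-allyl-5-hydroxy-8-prenyl-7,4'-bis-O-TBS-genistein | O=c1c(-c2ccc(O[Si](C)(C)C(C)(C)C)cc2)coc2c(CC=C(C)C)c(O[Si](C)(C)C(C)(C)C)c(CC=C)c(O)c12 | intermediate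
11 | 6-allyl-8-prenyl-5,7,4'-tris-O-TBS-genistein | O=c1c(-c2ccc(O[Si](C)(C)C(C)(C)C)cc2)coc2c(CC=C(C)C)c(O[Si](C)(C)C(C)(C)C)c(CC=C)c(O[Si](C)(C)C(C)(C)C)c12 | intermediate
12 | methacrolein (2-methylpropenal) | C=C(C)C=O | starting material
13 | 6-[(E)-3-methyl-4-oxobut-2-enyl]-8-prenyl-5,7,4'-tris-O-TBS-genistein | O=C/C(C)=C/Cc1c(O[Si](C)(C)C(C)(C)C)c(CC=C(C)C)c2occ(-c3ccc(O[Si](C)(C)C(C)(C)C)cc3)c(=O)c2c1O[Si](C)(C)C(C)(C)C | intermediate
14 | 6-[(E)-4-hydroxy-3-methylbut-2-enyl]-8-prenyl-5,7,4'-tris-O-TBS-genistein | OC/C(C)=C/Cc1c(O[Si](C)(C)C(C)(C)C)c(CC=C(C)C)c2occ(-c3ccc(O[Si](C)(C)C(C)(C)C)cc3)c(=O)c2c1O[Si](C)(C)C(C)(C)C | intermediate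
15 | (2R,3R)-epoxy alcohol: 6-{[(2R,3R)-3-(hydroxymethyl)-3-methyloxiran-2-yl]methyl}-8-prenyl-5,7,4'-tris-O-TBS-genistein | OC[C@@]1(C)O[C@@H]1Cc1c(O[Si](C)(C)C(C)(C)C)c(CC=C(C)C)c2occ(-c3ccc(O[Si](C)(C)C(C)(C)C)cc3)c(=O)c2c1O[Si](C)(C)C(C)(C)C | intermediate
16 | epoxy iodide: 6-{[(2R,3S)-3-(iodomethyl)-3-methyloxiran-2-yl]methyl}-8-prenyl-5,7,4'-tris-O-TBS-genistein | IC[C@@]1(C)O[C@@H]1Cc1c(O[Si](C)(C)C(C)(C)C)c(CC=C(C)C)c2occ(-c3ccc(O[Si](C)(C)C(C)(C)C)cc3)c(=O)c2c1O[Si](C)(C)C(C)(C)C | intermediate
17 | 6-[(2R)-2-hydroxy-3-methylbut-3-enyl]-8-prenyl-5,7,4'-tris-O-TBS-genistein | C=C(C)[C@H](O)Cc1c(O[Si](C)(C)C(C)(C)C)c(CC=C(C)C)c2occ(-c3ccc(O[Si](C)(C)C(C)(C)C)cc3)c(=O)c2c1O[Si](C)(C)C(C)(C)C | intermediate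
18 | 6-[(2R)-2-hydroxy-3-methylbut-3-enyl]-8-prenylgenistein (CNP0105386.1) | C=C(C)[C@H](O)Cc1c(O)c(CC=C(C)C)c2occ(-c3ccc(O)cc3)c(=O)c2c1O | target

## Step count and risk

Total: 12 steps. Longest linear sequence: 12 steps from genistein (1); prenol (3), allyl alcohol (7) and methacrolein (12) are commercial and enter directly.

**Step 9 (key step).** The substrate offers titanium other Lewis-basic sites (the pyranone carbonyl and three aryl silyl ethers), and two bulky silyloxy groups sit close to the reacting alkene. The likely failures are slow turnover, eroded face selectivity, and titanium-assisted opening of the product. The fallback sets out from enal 13 and returns at 15, replacing hydroxyl-directed electrophilic epoxidation by nucleophilic epoxidation under iminium catalysis. Aqueous H2O2 and a chiral primary amine salt (a 9-amino-9-deoxy-epi-cinchona alkaloid with an acid cocatalyst, the pseudoenantiomer chosen for the required sense) is a known method for alpha-branched enals. It should give the (2S,3R)-epoxy aldehyde (aldehyde numbering; same spatial arrangement as 15) F1. Reduction of F1 with NaBH4 at low temperature gives 15. The prenyl alkene is inert to this oxidant because it is not electron-poor.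

**Step 3.** Dienone 5 still has a hydrogen on C6. It may enolize before the Cope shift, leaving the reversed 1,1-dimethylallyl group on C6, or an ionic 1,3-shift may put a normal prenyl group there. The fallback sets out from 2 and returns at 10, reversing the order of the two alkylations so that C6 is blocked when the prenyl ether rearranges.
- Mitsunobu reaction of 2 with allyl alcohol (7) gives 5-O-allyl-7,4'-bis-O-TBS-genistein F2.
- Thermal Claisen rearrangement gives 6-allyl-5-hydroxy-7,4'-bis-O-TBS-genistein F3.
- Mitsunobu reaction with prenol (3) gives 6-allyl-5-O-prenyl-7,4'-bis-O-TBS-genistein F4.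
- Eu(fod)3 then takes the prenyl group through a dienone that has no hydrogen on C6 and can only aromatize after the shift to C8, giving 10.

**Step 7.** The allyl group lies between two silyloxy groups. Turnover may be sluggish, the double bond may migrate into conjugation with ring A, and under the forcing conditions then needed the prenyl alkene may enter metathesis. The fallback sets out from 2 and returns at 13, running the metathesis before any prenyl group exists.
- From 2, 5-O-allyl-7,4'-bis-O-TBS-genistein F2 and 6-allyl-5-hydroxy-7,4'-bis-O-TBS-genistein F3 are made as described for step 3.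
- Cross-metathesis of F3 with methacrolein (12) gives 5-hydroxy-6-[(E)-3-methyl-4-oxobut-2-enyl]-7,4'-bis-O-TBS-genistein F5.
- Mitsunobu reaction with prenol (3) gives its 5-O-prenyl ether F6.
- Eu(fod)3 carries the prenyl group past the blocked C6 to C8, giving 5-hydroxy-6-[(E)-3-methyl-4-oxobut-2-enyl]-8-prenyl-7,4'-bis-O-TBS-genistein F7. The enal chain is unlikely to migrate instead, because its shift would create a quaternary carbon.
- Silylation of F7 with TBSOTf and 2,6-lutidine gives 13.

**Step 10 (with step 11).** Iodide must displace at a carbon next to a fully substituted epoxide carbon. Slow substitution, and opening of the epoxide by iodide or by the zinc iodide formed in step 11, are the likely failures. The fallback sets out from 15 and returns at 17, replacing both steps by a radical fragmentation that needs no substitution at C4'' and no Lewis acid. Alcohol 15 is acylated with 1,1'-thiocarbonyldiimidazole to the O-(imidazol-1-ylthiocarbonyl) derivative F8. Bu3SnH and AIBN in hot toluene then generate the C4'' radical, which opens the oxirane at the C3''-O bond; the resulting alkoxy radical is reduced by the stannane to 17 with C2'' unchanged.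

## Further compounds

F1 | step 9 | (2S,3R)-epoxy aldehyde: 6-{[(2R,3S)-3-formyl-3-methyloxiran-2-yl]methyl}-8-prenyl-5,7,4'-tris-O-TBS-genistein | O=C[C@@]1(C)O[C@@H]1Cc1c(O[Si](C)(C)C(C)(C)C)c(CC=C(C)C)c2occ(-c3ccc(O[Si](C)(C)C(C)(C)C)cc3)c(=O)c2c1O[Si](C)(C)C(C)(C)C
F2 | step 3 | 5-O-allyl-7,4'-bis-O-TBS-genistein | O=c1c(-c2ccc(O[Si](C)(C)C(C)(C)C)cc2)coc2cc(O[Si](C)(C)C(C)(C)C)cc(OCC=C)c12
F3 | step 3 | 6-allyl-5-hydroxy-7,4'-bis-O-TBS-genistein | O=c1c(-c2ccc(O[Si](C)(C)C(C)(C)C)cc2)coc2cc(O[Si](C)(C)C(C)(C)C)c(CC=C)c(O)c12
F4 | step 3 | 6-allyl-5-O-prenyl-7,4'-bis-O-TBS-genistein | O=c1c(-c2ccc(O[Si](C)(C)C(C)(C)C)cc2)coc2cc(O[Si](C)(C)C(C)(C)C)c(CC=C)c(OCC=C(C)C)c12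
F5 | step 7 | 5-hydroxy-6-[(E)-3-methyl-4-oxobut-2-enyl]-7,4'-bis-O-TBS-genistein | O=C/C(C)=C/Cc1c(O[Si](C)(C)C(C)(C)C)cc2occ(-c3ccc(O[Si](C)(C)C(C)(C)C)cc3)c(=O)c2c1O
F6 | step 7 | 6-[(E)-3-methyl-4-oxobut-2-enyl]-5-O-prenyl-7,4'-bis-O-TBS-genistein | O=C/C(C)=C/Cc1c(O[Si](C)(C)C(C)(C)C)cc2occ(-c3ccc(O[Si](C)(C)C(C)(C)C)cc3)c(=O)c2c1OCC=C(C)C
F7 | step 7 | 5-hydroxy-6-[(E)-3-methyl-4-oxobut-2-enyl]-8-prenyl-7,4'-bis-O-TBS-genistein | O=C/C(C)=C/Cc1c(O[Si](C)(C)C(C)(C)C)c(CC=C(C)C)c2occ(-c3ccc(O[Si](C)(C)C(C)(C)C)cc3)c(=O)c2c1O
F8 | step 10 | O-(imidazol-1-ylthiocarbonyl) derivative of the (2R,3R)-epoxy alcohol 15 | S=C(n1ccnc1)OC[C@@]1(C)O[C@@H]1Cc1c(O[Si](C)(C)C(C)(C)C)c(CC=C(C)C)c2occ(-c3ccc(O[Si](C)(C)C(C)(C)C)cc3)c(=O)c2c1O[Si](C)(C)C(C)(C)C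
A1 | alternative 1 | 2-bromo-3,5-bis(SEM-oxy)-4-[(2R)-2-(TBS-oxy)-3-methylbut-3-enyl]-6-prenylphenyl 3-methoxy-2-[4-(SEM-oxy)phenyl]acrylate (SEM = 2-(trimethylsilyl)ethoxymethyl) | C=C(C)[C@H](O[Si](C)(C)C(C)(C)C)Cc1c(OCOCC[Si](C)(C)C)c(CC=C(C)C)c(OC(=O)C(=COC)c2ccc(OCOCC[Si](C)(C)C)cc2)c(Br)c1OCOCC[Si](C)(C)C
A2 | alternative 1 | 5,7,4'-tris-O-SEM-2''-O-TBS derivative of 18 | C=C(C)[C@H](O[Si](C)(C)C(C)(C)C)Cc1c(OCOCC[Si](C)(C)C)c(CC=C(C)C)c2occ(-c3ccc(OCOCC[Si](C)(C)C)cc3)c(=O)c2c1OCOCC[Si](C)(C)C
A3 | alternative 2 | 6-iodo-8-prenyl-5,7,4'-tri-O-acetylgenistein | CC(=O)Oc1ccc(-c2coc3c(CC=C(C)C)c(OC(C)=O)c(I)c(OC(C)=O)c3c2=O)cc1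
A4 | alternative 2 | vinylboronic acid pinacol ester | C=CB1OC(C)(C)C(C)(C)O1
A5 | alternative 2 | isopropenyllithium | [Li]C(C)=C
A6 | alternative 2 | 5,7,4'-tri-O-acetyl-8-prenylgenistein carrying the C6 chain with a pinacol boronate at C2'' in place of the hydroxyl (same spatial arrangement) | C=C(C)[C@H](B1OC(C)(C)C(C)(C)O1)Cc1c(OC(C)=O)c(CC=C(C)C)c2occ(-c3ccc(OC(C)=O)cc3)c(=O)c2c1OC(C)=O
A7 | alternative 3 | 2-diazo-5-methyl-1-{4-oxo-5-[4-(TBS-oxy)phenyl]-4H-pyran-2-yl}hex-4-en-1-one | CC(C)=CCC(=[N+]=[N-])C(=O)c1cc(=O)c(-c2ccc(O[Si](C)(C)C(C)(C)C)cc2)co1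
A8 | alternative 3 | (4R)-4-(TBS-oxy)-5-methyl-1-(triisopropylsilyloxy)hex-5-en-1-yne | C=C(C)[C@H](O[Si](C)(C)C(C)(C)C)CC#CO[Si](C(C)C)(C(C)C)C(C)C
A9 | alternative 3 | 5-hydroxy-7-O-triisopropylsilyl-4'-O,2''-O-bis-TBS derivative of 18 | C=C(C)[C@H](O[Si](C)(C)C(C)(C)C)Cc1c(O[Si](C(C)C)(C(C)C)C(C)C)c(CC=C(C)C)c2occ(-c3ccc(O[Si](C)(C)C(C)(C)C)cc3)c(=O)c2c1O
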